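0.0440 M of Q is what dawn lacks for two Q on every D, so Q is the limiting reagent there, and the dispute is over where that shortfall lands.

all flasks: D 0.089 M

|  | Q | remark | time |
|---|---|---|---|
| epsilon | 0.15 M | run made earlier |  |
| gamma | 0.16 M | run made earlier |  |
| beta | 0.23 M | run made earlier |  |
| dawn | 0.134 M |  | 30 min |
| spring | 0.178 M |  | 30 min |
| summer | 0.222 M |  | 30 min |

| run | time / min | Q.D.Q / % |
|---|---|---|
| epsilon | 2.50 | 57.1 |
| epsilon | 5.00 | 66.8 |
| epsilon | 8.00 | 68.3 |
| epsilon | 15.0 | 68.8 |
| epsilon | 30.0 | 68.4 |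
| gamma | 2.50 | 63.7 |
| gamma | 5.00 | 72.1 |
| gamma | 8.00 | 77.7 |
| gamma | 15.0 | 79.2 |
| gamma | 30.0 | 80.4 |
| beta | 2.50 | 89.1 |
| beta | 8.00 | 97.8 |
| beta | 15.0 | 97.5 |
| beta | 20.0 | 96.1 |
| beta | 30.0 | 96.8 |

(each reading ± 1 percentage point)

- for Q.D.Q the X are counted in
- as a solid, counted per litre of solution: X
- candidate steps: D + Q -> D.Q; Q + D.Q -> Q.D.Q; Q + Q.D.Q <-> Q.Q.D.Q; X <-> Q.D.Q

- how much Q.D.Q is there at the end, in percent of the D charged: for each flask in turn (dawn, spring, summer)

Each Q bound moves one D up one rung, from D to D.Q, to Q.D.Q, to Q.Q.D.Q, and Q.D.Q may also crystallise as X, which is counted within Q.D.Q.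

The first chemist, who made the forecast, argues that “Each Q consumed makes one step up the ladder”. By my own reckoning dawn's 50.6% is its ladder count, the Q charged per D charged less one. The count gives 68.5% for epsilon, against a reading of 68.4%, and 79.8% for gamma, against 80.4%, with a scatter of 1 percentage point.

The second chemist treats D and D.Q as competing substrates for one pool of Q, so that D.Q can take Q while D remains. Her own balance, with unbound Q set aside, is that Q.D.Q equals the ladder count plus the D left, less twice the Q.Q.D.Q. She gives no figure for dawn, but she places it above the count. Her answer to epsilon and gamma is that epsilon lacked 0.0280 M of Q, less than dawn, and she expects the D left to grow with the shortfall.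

The forecast for dawn, spring and summer is 50.5%, 94.5% and 97.2%.

The simulation gives 56.0%, 95.7% and 95.7%, so dawn stands 5.5 points above the forecast, on the second chemist's side of the count.

    D + Q → D.Q (k = 0.434 /M/s)
    Q + D.Q → Q.D.Q (k = 0.212 /M/s)
    Q + Q.D.Q ⇌ Q.Q.D.Q (K = 74.0 /M, k = 0.0186 /M/s)
    X ⇌ Q.D.Q, rate k4*(cs4 - [Q.D.Q]) while solid is left; crystals form when [Q.D.Q] > cs4 (solubility = 3.00 mM, k = 0.556 /s)

In dawn the half-life of D.Q by Q + D.Q goes from 0.64 min at 0.229 min to 130 h at 30.0 min, far longer than the 30 min of the flask. With 0.00510% of its Q unbound, dawn holds 6.00% of D and 37.7% of D.Q, and the count plus that D, less twice the 0.283% of Q.Q.D.Q, reads 56.0%. Spring is the ladder view's region, with 0.0249% of D: its count of 100%, less the unbound Q, 2.47% of the D charged, plus that D, less twice the 0.931% of Q.Q.D.Q, reads 95.7%.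

The runs come from a simulation for substances that don't exist; the scatter is artificial.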